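The earlier runs and the new flask are simulated on assumed constants, noise included.

The pitfall is to assume Q falls in plain inverse proportion to J. Measure the fall instead. Count J as a fraction of the E charged: 0.507 in the midnight run, 2.00 in the spring run, 1.00 in the flask.

| setting | midnight | spring | flask |
|---|---|---|---|
| E | 0.75 M | 0.75 M | 0.75 M |
| G | 0.75 M | 0.75 M | 0.750 M |
| J | 0.38 M | 1.5 M | 0.750 M |
| remark | run made earlier | run made earlier |  |
| time |  |  | 10 d |
| volume of the second phase over the first |  |  | 0.50 |

| run | time / d | Q / % |
|---|---|---|
| midnight | 1.67 | 0.2 |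
| midnight | 3.00 | 4.6 |
| midnight | 5.00 | 4.7 |
| midnight | 6.00 | 4.9 |
| midnight | 8.00 | 4.8 |
| midnight | 10.0 | 7.6 |
| midnight | 12.0 | 8.8 |
| spring | 0.625 | 1.3 |
| spring | 1.67 | 1.2 |
| spring | 3.00 | 0.7 |
| spring | 5.00 | 2.7 |
| spring | 8.00 | 1.4 |
| spring | 10.0 | 2.4 |
| spring | 12.0 | 2.2 |

(each reading ± 1 percentage point)

- the Q standing at 10 d, as a percentage of the E charged
- the change that raises the amount of Q at 10 d, in percent of the E charged most ("none" if none brings more than 2 percentage points) (gamma / epsilon / none)
- amount of Q at 10 d, in percent of the E charged, after gamma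

- gamma: doubling the transfer coefficient of G, all else as stated
- epsilon: doubling the amount of G, all else as stated

Fold the two readings at 10 d into one number: the log of their Q ratio over the log of their J ratio. This gives 0.840. Call it n, the apparent order of Q in J. It says how steeply Q, as a fraction of the charge, falls as J rises; at 1, Q is inversely proportional to J.

Now read the flask off it. The midnight reading 7.6%, scaled by the J ratio to the power n, gives 4.29%. Was one number enough? The pair at 12.0 d gives n of 1.01, and so 3.83%. A reading scatters by 1 percentage point, so the two values agree, but two runs cannot show whether n bends between them.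

The forecast says 5%, range 3.8% to 6.3%, which is higher than this reckoning. It picks epsilon and gives 6.5% after gamma, range 4.5% to 10%. Its ground: “four times the J gives about a third of the Q”.

The flask gives 5.78%, above the reckoning, with epsilon best at 5.1 points and 7.96% after gamma. Above the flask's charges, the nearest settings where this answer has moved by 5 points are J at 2.76 M and, moved separately, G at 1.48 M, so a run there reading otherwise would test the forecast. Put the answer back in: from the flask to the spring reading, n comes to 1.27, steeper than the first value.

    Z ⇌ G, rate k1*([Z] - [G]/K1) per volume of the first phase (partition coefficient = 24.0, kL = 4.60 × 10⁻⁶ s⁻¹)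
    E + Z → Q (k = 8.20 × 10⁻⁶ L mol⁻¹ s⁻¹)
    Z → L (k = 3.00 × 10⁻⁶ s⁻¹)
    E + J → D (k = 5.60 × 10⁻⁶ L mol⁻¹ s⁻¹)

Take a neighbour flask with 1.9 M of J, which is 2.53 equiv to E. The steeper n gives 1.78%; the computed result is 1.53%, a little lower.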